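The numbers in the tables are simulated for substances that don't exist; the scatter is artificial.

If every pre-initiator begins one chain, the average chain length is a count of turnovers: free monomer consumed per chain. Its upper bound is the **turnover ceiling**, free monomer charged per pre-initiator charged, which for the new flask was 357. Reaching 300 therefore needed 84.0% of the free monomer to react.

| setting | Tuesday's | Thursday's | flask |
|---|---|---|---|
| free monomer | 0.050 M | 0.075 M | 0.10 M |
| pre-initiator | 0.28 mM | 0.28 mM | 0.28 mM |
| remark | run made earlier | run made earlier |  |
| time |  |  | 12 h |

| run | time / h | monomer in chains / % | free monomer / % |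
|---|---|---|---|
| Tuesday's | 2.50 | 51.2 | 48.0 |
| Tuesday's | 5.00 | 81.3 | 19.0 |
| Tuesday's | 8.00 | 93.6 | 6.4 |
| Tuesday's | 10.0 | 96.6 | 1.9 |
| Thursday's | 1.33 | 26.6 | 73.1 |
| Thursday's | 3.00 | 61.3 | 39.9 |
| Thursday's | 6.00 | 87.2 | 12.5 |
| Thursday's | 10.0 | 96.3 | 3.5 |

(scatter of a reading: 0.5 percentage points)

* whether the average number of monomer units in a chain (chains begun, living or dead) reaches 300 by 12 h (yes / no)
* average number of monomer units in a chain (chains begun, living or dead) at 12 h

- the average divides the monomer in chains by the number of chains begun, living and dead together
- the earlier runs do not show the number of chains; that part of a forecast is a guess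

I first read a decay rate k, the slope of ln(free monomer) against time. Thursday's run gave 0.387 h⁻¹ between its middle readings and Tuesday's gave 0.371 h⁻¹, although the charges differed. I treated the decay as pseudo-first-order, with a time constant of 2.58 h, and assumed that the new flask followed it. Thursday's earliest reading gave a lower slope, 0.236 h⁻¹, so I left it out.

I then reached the count for the new flask at 12 h in two ways. Carrying Thursday's free monomer forward from 6.00 h left 1.23%, which gave the new flask 353 turnovers. Carrying forward the part of the charge not yet in chains on Thursday at 10.0 h left 1.71%, which gave 351. The two ways share k but start from different columns, and they agreed.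

Tuesday's last readings parted: free monomer read 1.9%, while monomer in chains implied 3.40%, a gap of 1.5 percentage points against a scatter of 0.5 points. Tuesday's free monomer at 5.00 h, carried forward with Thursday's k, gave 2.75%, between the two, so neither reading was convicted. Carried to 12 h, the gap was worth 2.47 turnovers. The real risk was the chain count, which the runs do not show: my count stayed above 300 unless chains exceeded the pre-initiator charge by 17.6%.

The forecast said yes, with an average of 350, on the condition “each pre-initiator starts one chain”.

The flask gave yes, with an average of 350 at 12 h.

    free monomer + living end → monomer in chains + living end, rate k1*[living end]*[free monomer] (k = 23.0 L mol⁻¹ min⁻¹)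
    monomer in chains → over-reaction product (k = 1.40 × 10⁻⁵ min⁻¹)
    free monomer + initiator → living end + monomer in chains (k = 12.0 L mol⁻¹ min⁻¹)
    pre-initiator → initiator (k = 0.0270 min⁻¹)

In this flask the average passed 300 at 5.40 h, with 84.2% of the free monomer reacted. At 1.20 h, the ceiling times the 22.7% reacted gave 80.9, less than the flask's average of 94.9, and 14.3% of the pre-initiator's charge still stood in the flask.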